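**The problem**

The target is a γ‑butyrolactone (O1, C2=O, C3, C4, C5H2). C3 carries a hydroxyl and a benzylic CH2 (C7, ring B); C4 carries a hydroxy(aryl)methyl group (C6, ring A). C3 (S), C4 (R) and C6 (R) are contiguous stereocentres, and this numbering is used for all intermediates. C3 is a fully substituted carbinol whose hydroxyl is cis to the C4 side chain and whose benzyl group is trans to it. An α‑benzyl lactone enolate should take an oxygen electrophile trans to the C4 substituent, so late hydroxylation would give the wrong C3 epimer; the order and face of bond formation at C3 is the central problem. C6 lies outside the ring and has to be controlled from C4 (1,2) or C3 (1,3); only the C3 oxygen offers a dependable handle. Rings A and B are the same 4‑hydroxy‑3‑methoxyphenyl group, so they must enter as two different reactive forms of one building block. The 4‑hydroxybenzylic alcohol at C6 ionises easily (quinone methide), which invites epimerisation, hydrogenolysis and Friedel–Crafts closure onto ring B, so acid, hydrogenolysis and unbuffered base must be avoided once it exists. The enabling feature is the chain O–C3–C4–C6–O, a 1,3‑dioxygenated unit whose ends are cis on the lactone ring. With C6 at the ketone level it is a β‑hydroxy ketone, the ring‑opened form of a 2‑isoxazoline (O–N=C6–C4–C3) cis‑fused to the lactone across C3–C4, which is what a nitrile oxide gives on adding to the C3=C4 bond of a 3‑benzylbutenolide.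

**Retrosynthesis**

19 ⇒ 18 ⇒ 16. The two aryl O–Si bonds are cut first (buffered fluoride at the end), then the C6–H bond, which leads back to aryl ketone 16. Cutting C6–H rather than C4–C6 at this stage lets the tertiary C3 hydroxyl set C6 by internal hydride delivery (through alkoxyborohydride 17) and keeps the ionisable benzylic alcohol out of every earlier step. The precursor has one stereocentre fewer. The forward reduction must be intramolecular; open‑chain or chelate‑controlled hydride addition would be expected to favour the C6 epimer.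

16 ⇒ 14. The β‑hydroxy ketone is written as its 2‑isoxazoline: in the forward sense the N–O bond is cleaved and imine 15 is hydrolysed. A true aldol cut of C3–C4 would need the enolate of a β‑acyloxy ketone and an enolisable 3‑arylpyruvate, both of which misbehave. The isoxazoline hides the retro‑aldol‑ and elimination‑prone ketol until two steps from the end and is inert to the silane and Lewis acid used before that. The forward step must cleave N–O without reducing the aryl ketone it releases.

14 ⇒ 13. One C5–H bond is exchanged for a C5–O(menthyl) bond. The precursor is slightly larger, but this acetal carbon is the only stereocentre present before the key step and it is removed without trace. The forward ionic hydrogenation is placed here because neither an aryl ketone nor a benzylic alcohol is yet present.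

13 ⇒ 9 + 12. The C4–C6 and C3–O bonds are cut together as a (3+2) cycloaddition of nitrile oxide 12 (ring A and C6; made from oxime 10 through chloride 11) to the C3=C4 bond of benzylbutenolide 9. The neighbouring cuts, C3–C7 or C3–O last, each rest on a sequence of enolate steps whose facial bias is the wrong one for the hydroxyl. Here the suprafacial addition forces the C3 oxygen and C6 to be cis, and the C5 alkoxy group decides the face. The precursor 9 has no stereocentre except the auxiliary and no sp3 ring carbon except C5. The forward reaction has to add anti to the C5–O bond, with oxygen going to C3 and carbon to C4.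

9 ⇒ 7 + 4; 7 ⇒ 5; 12 and 4 ⇒ 2 ⇒ 1. The C3–C7 bond is cut at the sp2 carbon: Negishi coupling of bromobutenolide 7 with benzylzinc 8 (from bromide 4) avoids any enolate benzylation. 7 comes from the chiral butenolide 5 through dibromide 6. Both aryl units derive from silylated vanillin 2 (from 1): reduction and bromination (3, 4) give ring B as a nucleophile precursor, and oximation (10) gives ring A as a 1,3‑dipole precursor.

**Roads not taken**

Alternative 1: the obvious route cuts C3–O and C3–C7 on a preformed 4‑substituted lactone. Lactone A1 (C4 and C6 already set, C6–O silylated) is hydroxylated through its enolate to A2. The forward key step is benzylation of the dianion of A2 with 4, trans to the C4 substituent. The chosen plan is better for three reasons.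
- The C3 configuration there depends only on the order of two strong‑base steps (oxygen before benzyl).
- None of the three stereocentres is created by the key step, and A1 still has to be made as one stereoisomer.
- The benzylic C6–O group is carried through three enolate operations.

Alternative 2: cut C3–C4 by carbene transfer. Diazoacetate A3 would close the lactone by intramolecular cyclopropanation with a chiral dirhodium tetracarboxamidate, Rh2(MPPIM)4, in the enantiomeric form that leads to the (1S,5R) series. This gives the donor–acceptor cyclopropane A4; opening by water at C6 with inversion and silylation would give A1. The cyclopropanation sets C4 and encodes C6 through the E‑alkene, but it ends at A1, so C3 still needs the hydroxylation–benzylation sequence of Alternative 1. The stereospecific opening also competes with plain ionisation when the donor is a 4‑silyloxy‑3‑methoxyphenyl group, and the route is longer.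

Alternative 3: cut C3–C4 by a [3,3] shift. The Z‑allylic ester A5, with C6 preset, would undergo Ireland–Claisen rearrangement through the chelated ketene acetal to acid A6, setting C3 and C4 together; ozonolysis with reductive work‑up and lactonisation would follow. The chosen plan is better for three reasons.
- The face selectivity at C4 rests on 1,2‑induction from C6, where an aryl and a silyloxy group compete.
- One carbon has to be excised again, and the run‑up (enantioselective propargylic alcohol, Z‑reduction, aryllactate ester) is longer.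
- The C3 oxygen needs a chelating protecting group whose removal is acidic, which the C6 benzylic ether does not tolerate.

Key step: step 7

Remark: 5 is taken as a purchasable chiral building block (otherwise two operations from furfural and (−)‑menthol); TBSO stands for tert‑butyldimethylsilyloxy and menthyloxy for (1R,2S,5R)‑2‑isopropyl‑5‑methylcyclohexyloxy.

Step 1
Reactants: 1 vanillin (4‑hydroxy‑3‑methoxybenzaldehyde)
Product: 2 4‑(TBSO)‑3‑methoxybenzaldehyde
Conditions: TBSCl, imidazole, DMF, 25 °C
Reagents that add atoms: tert‑butyldimethylsilyl chloride, CC(C)(C)[Si](C)(C)Cl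
Why: Silylation of a phenol; the aryl silyl ether should survive the organozinc, silane, nickel and borohydride steps and is removed at the end by fluoride without acid or hydrogen.

Step 2
Reactants: 2 4‑(TBSO)‑3‑methoxybenzaldehyde
Product: 3 [4‑(TBSO)‑3‑methoxyphenyl]methanol
Conditions: NaBH4, MeOH, 0 °C
Reagents that add atoms: none
Why: Borohydride reduction of an aryl aldehyde; short contact at 0 °C should leave the aryl silyl ether intact.

Step 3
Reactants: 3 [4‑(TBSO)‑3‑methoxyphenyl]methanol
Product: 4 4‑(bromomethyl)‑1‑(TBSO)‑2‑methoxybenzene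
Conditions: CBr4, PPh3, CH2Cl2, 0 °C
Reagents that add atoms: carbon tetrabromide, BrC(Br)(Br)Br
Why: Appel reaction under neutral conditions; the electron‑rich benzyl bromide is used at once.

Step 4
Reactants: 5 (5R)‑5‑(menthyloxy)furan‑2(5H)‑one
Product: 7 (5R)‑3‑bromo‑5‑(menthyloxy)furan‑2(5H)‑one, via trans‑dibromide 6 (not isolated)
Conditions: Br2, CH2Cl2, 0 °C; then Et3N, 0 to 25 °C
Reagents that add atoms: bromine, BrBr
Why: Anti addition of bromine to the enoate, then E1cB loss of HBr through the acidic C3–H, leaves bromine on C3 (α‑bromination of an enoate); C5 is not involved.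

Step 5
Reactants: 4 4‑(bromomethyl)‑1‑(TBSO)‑2‑methoxybenzene; 7 (5R)‑3‑bromo‑5‑(menthyloxy)furan‑2(5H)‑one
Product: 9 (5R)‑3‑[4‑(TBSO)‑3‑methoxybenzyl]‑5‑(menthyloxy)furan‑2(5H)‑one, via benzylzinc bromide 8 (not isolated)
Conditions: 4, Zn dust, LiCl, THF, 25 °C; then 7, Pd(PPh3)4 (3 mol%), THF, 25 to 45 °C
Reagents that add atoms: none
Why: LiCl‑promoted zinc insertion into the benzylic bromide and Negishi coupling with the α‑bromo enoate; the C3–C7 bond is made at sp2 carbon under neutral conditions, so the C3=C4 bond and the acetal C5–H stay in place.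

Step 6
Reactants: 2 4‑(TBSO)‑3‑methoxybenzaldehyde
Product: 10 (E)‑4‑(TBSO)‑3‑methoxybenzaldehyde oxime
Conditions: NH2OH·HCl, NaOAc, EtOH/H2O, 25 °C
Reagents that add atoms: hydroxylamine hydrochloride, Cl.NO
Why: Oxime condensation; 10 is the stable precursor of the nitrile oxide.

Step 7
Reactants: 10 (E)‑4‑(TBSO)‑3‑methoxybenzaldehyde oxime; 9 (5R)‑3‑[4‑(TBSO)‑3‑methoxybenzyl]‑5‑(menthyloxy)furan‑2(5H)‑one
Product: 13 (3aR,4R,6aS)‑6a‑[4‑(TBSO)‑3‑methoxybenzyl]‑3‑[4‑(TBSO)‑3‑methoxyphenyl]‑4‑(menthyloxy)‑3a,4‑dihydrofuro[3,4‑d]isoxazol‑6(6aH)‑one, via hydroximoyl chloride 11 (not isolated), via nitrile oxide 12 (not isolated)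
Conditions: 10, NCS, DMF, 25 °C; then 9 (limiting), KHCO3 (solid), EtOAc, 25 to 40 °C, 11 in excess and added in portions
Reagents that add atoms: none
Why: Huisgen (3+2) cycloaddition of a nitrile oxide: 11 loses HCl on solid KHCO3, so 12 forms slowly and adds in a concerted, asynchronous step across C3=C4 of 9 before it can dimerise. The closest known reactions are nitrile oxide cycloadditions to 5‑alkoxyfuran‑2(5H)‑ones, which occur on the face anti to the alkoxy group, and to trisubstituted α‑alkyl enoates. One ring is closed, the 2‑isoxazoline O–N=C6–C4–C3; both new bonds (C4–C6 and C3–O) form suprafacially on the alkene, so the ring can only be cis‑fused to the lactone, with the C3 oxygen and C6 on one face and the benzyl group on the other. C3 and C4 are set together: their relative configuration follows from the suprafacial addition and their absolute configuration from the C5 menthyloxy group, which blocks its own face and should give the (3aR,4R,6aS) adduct. The further selectivity needed is regiochemical, oxygen to C3 and carbon to C4: the benzyl group makes C3 fully substituted, and the bulkier carbon terminus, whose bond is the more advanced in the transition state, should go to the CH terminus C4 as with other trisubstituted alkenes and α‑alkyl acrylates. Limiting 9, portionwise 11 and a heterogeneous weak base keep the concentration of 12 low and spare the base‑sensitive acetal C5–H.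

Step 8
Reactants: 13 the (3aR,4R,6aS) cycloadduct
Product: 14 (3aS,6aS)‑6a‑[4‑(TBSO)‑3‑methoxybenzyl]‑3‑[4‑(TBSO)‑3‑methoxyphenyl]‑3a,4‑dihydrofuro[3,4‑d]isoxazol‑6(6aH)‑one
Conditions: Et3SiH, TMSOTf (0.2 equiv), CH2Cl2, −40 to 0 °C
Reagents that add atoms: none
Why: Ionic hydrogenation of an acetal: silylation of the menthyloxy oxygen, ionisation to the ring‑oxygen‑stabilised oxocarbenium ion at C5 and hydride transfer from the silane; C5 becomes CH2, so no stereocentre is formed, and no ketone or benzylic C–O bond is yet present to be reduced.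

Step 9
Reactants: 14 the (3aS,6aS) isoxazoline lactone
Product: 16 (3S,4S)‑3‑hydroxy‑4‑[4‑(TBSO)‑3‑methoxybenzoyl]‑3‑[4‑(TBSO)‑3‑methoxybenzyl]dihydrofuran‑2(3H)‑one, via β‑hydroxy imine 15 (not isolated)
Conditions: Raney Ni, H2 (1 atm), B(OH)3, MeOH/THF/H2O, 25 °C
Reagents that add atoms: water, O
Why: Hydrogenolysis of the isoxazoline N–O bond and boric‑acid‑buffered hydrolysis of the imine (the isoxazoline route to aldols); the near‑neutral medium should avoid retro‑aldol cleavage of C3–C4 and β‑elimination of the lactone carboxylate, and C3 and C4 are not touched.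

Step 10
Reactants: 16 the (3S,4S) β‑hydroxy ketone
Product: 18 (3S,4R)‑3‑hydroxy‑4‑{(R)‑hydroxy[4‑(TBSO)‑3‑methoxyphenyl]methyl}‑3‑[4‑(TBSO)‑3‑methoxybenzyl]dihydrofuran‑2(3H)‑one, via alkoxydiacetoxyborohydride 17 (not isolated)
Conditions: Me4NBH(OAc)3, MeCN/AcOH (2:1), −20 °C; aqueous sodium potassium tartrate work‑up
Reagents that add atoms: none
Why: Evans–Saksena reduction: the C3 hydroxyl exchanges onto boron and hydride is delivered to C6 through a chair six‑membered transition state with ring A and the C3 benzyl group equatorial and the lactone carbonyl axial, which should give the 6R carbinol; the reagent does not reduce the lactone, and the low temperature limits ionisation of the new benzylic alcohol.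

Step 11
Reactants: 18 the bis‑silyl ether
Product: 19 (3S,4R)‑3‑hydroxy‑4‑[(R)‑hydroxy(4‑hydroxy‑3‑methoxyphenyl)methyl]‑3‑(4‑hydroxy‑3‑methoxybenzyl)dihydrofuran‑2(3H)‑one
Conditions: TBAF, AcOH, THF, 0 °C
Reagents that add atoms: none
Why: Fluoride cleavage of both aryl silyl ethers; acetic acid protonates the phenoxides, so quinone methide chemistry at C6 and translactonisation should not occur (the isomeric lactone through the C6 oxygen would also place aryl and hydroxymethyl cis).

**Compound list**

1 | vanillin (4‑hydroxy‑3‑methoxybenzaldehyde) | COc1cc(C=O)ccc1O | starting material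
2 | 4‑(TBSO)‑3‑methoxybenzaldehyde | COc1cc(C=O)ccc1O[Si](C)(C)C(C)(C)C | intermediate
3 | [4‑(TBSO)‑3‑methoxyphenyl]methanol | COc1cc(CO)ccc1O[Si](C)(C)C(C)(C)C | intermediate
4 | 4‑(bromomethyl)‑1‑(TBSO)‑2‑methoxybenzene | COc1cc(CBr)ccc1O[Si](C)(C)C(C)(C)C | intermediate
5 | (5R)‑5‑(menthyloxy)furan‑2(5H)‑one | O=C1C=C[C@H](O[C@@H]2C[C@H](C)CC[C@H]2C(C)C)O1 | starting material
6 | 3,4‑trans‑dibromo‑5‑(menthyloxy)dihydrofuran‑2(3H)‑one (bromine on C4 anti to the C5 alkoxy group) | O=C1[C@H](Br)[C@@H](Br)[C@H](O[C@@H]2C[C@H](C)CC[C@H]2C(C)C)O1 | intermediate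
7 | (5R)‑3‑bromo‑5‑(menthyloxy)furan‑2(5H)‑one | O=C1C(Br)=C[C@H](O[C@@H]2C[C@H](C)CC[C@H]2C(C)C)O1 | intermediate
8 | [4‑(TBSO)‑3‑methoxybenzyl]zinc bromide | COc1cc(C[Zn]Br)ccc1O[Si](C)(C)C(C)(C)C | intermediate
9 | (5R)‑3‑[4‑(TBSO)‑3‑methoxybenzyl]‑5‑(menthyloxy)furan‑2(5H)‑one | COc1cc(CC2=C[C@H](O[C@@H]3C[C@H](C)CC[C@H]3C(C)C)OC2=O)ccc1O[Si](C)(C)C(C)(C)C | intermediate
10 | (E)‑4‑(TBSO)‑3‑methoxybenzaldehyde oxime | COc1cc(/C=N/O)ccc1O[Si](C)(C)C(C)(C)C | intermediate
11 | (Z)‑4‑(TBSO)‑N‑hydroxy‑3‑methoxybenzimidoyl chloride | COc1cc(/C(Cl)=N/O)ccc1O[Si](C)(C)C(C)(C)C | intermediate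
12 | 4‑(TBSO)‑3‑methoxybenzonitrile oxide | COc1cc(C#[N+][O-])ccc1O[Si](C)(C)C(C)(C)C | intermediate
13 | (3aR,4R,6aS)‑6a‑[4‑(TBSO)‑3‑methoxybenzyl]‑3‑[4‑(TBSO)‑3‑methoxyphenyl]‑4‑(menthyloxy)‑3a,4‑dihydrofuro[3,4‑d]isoxazol‑6(6aH)‑one | O=C1O[C@@H](O[C@@H]3C[C@H](C)CC[C@H]3C(C)C)[C@@H]2C(c4ccc(O[Si](C)(C)C(C)(C)C)c(OC)c4)=NO[C@]12Cc5ccc(O[Si](C)(C)C(C)(C)C)c(OC)c5 | intermediate
14 | (3aS,6aS)‑6a‑[4‑(TBSO)‑3‑methoxybenzyl]‑3‑[4‑(TBSO)‑3‑methoxyphenyl]‑3a,4‑dihydrofuro[3,4‑d]isoxazol‑6(6aH)‑one | O=C1OC[C@@H]2C(c4ccc(O[Si](C)(C)C(C)(C)C)c(OC)c4)=NO[C@]12Cc5ccc(O[Si](C)(C)C(C)(C)C)c(OC)c5 | intermediate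
15 | (3S,4S)‑3‑hydroxy‑4‑{imino[4‑(TBSO)‑3‑methoxyphenyl]methyl}‑3‑[4‑(TBSO)‑3‑methoxybenzyl]dihydrofuran‑2(3H)‑one | COc1cc(C[C@@]2(O)C(=O)OC[C@@H]2C(=N)c2ccc(O[Si](C)(C)C(C)(C)C)c(OC)c2)ccc1O[Si](C)(C)C(C)(C)C | intermediate
16 | (3S,4S)‑3‑hydroxy‑4‑[4‑(TBSO)‑3‑methoxybenzoyl]‑3‑[4‑(TBSO)‑3‑methoxybenzyl]dihydrofuran‑2(3H)‑one | COc1cc(C[C@@]2(O)C(=O)OC[C@@H]2C(=O)c2ccc(O[Si](C)(C)C(C)(C)C)c(OC)c2)ccc1O[Si](C)(C)C(C)(C)C | intermediate
17 | tetramethylammonium diacetoxy(hydrido)borate of the C3 alkoxide of 16 | COc1cc(C[C@@]2(O[BH-](OC(C)=O)OC(C)=O)C(=O)OC[C@@H]2C(=O)c2ccc(O[Si](C)(C)C(C)(C)C)c(OC)c2)ccc1O[Si](C)(C)C(C)(C)C.C[N+](C)(C)C | intermediate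
18 | (3S,4R)‑3‑hydroxy‑4‑{(R)‑hydroxy[4‑(TBSO)‑3‑methoxyphenyl]methyl}‑3‑[4‑(TBSO)‑3‑methoxybenzyl]dihydrofuran‑2(3H)‑one | COc1cc(C[C@@]2(O)C(=O)OC[C@@H]2[C@@H](O)c2ccc(O[Si](C)(C)C(C)(C)C)c(OC)c2)ccc1O[Si](C)(C)C(C)(C)C | intermediate
19 | (3S,4R)‑3‑hydroxy‑4‑[(R)‑hydroxy(4‑hydroxy‑3‑methoxyphenyl)methyl]‑3‑(4‑hydroxy‑3‑methoxybenzyl)dihydrofuran‑2(3H)‑one | COc1cc(C[C@@]2(O)C(=O)OC[C@@H]2[C@@H](O)c2ccc(O)c(OC)c2)ccc1O | target

**Step count and risks**

Total steps: 11. Longest linear sequence: 9 steps (1 → 2 → 3 → 4 → 9 → 13 → 14 → 16 → 18 → 19; steps 1, 2, 3, 5, 7, 8, 9, 10, 11).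

Least certain steps:

Step 7 (key step). The cycloaddition to a trisubstituted, cross‑conjugated alkene may be slow enough that dimerisation of the nitrile oxide outruns it. The carbon terminus may also attack C3 (reversed regiochemistry), because the parent butenolide has the opposite electronic preference and only the C3 benzyl group opposes it. Base‑induced epimerisation at C5 would erode the enantiomeric purity. The fallback sets out from 5 and 2 and rejoins the route at 16, using enolate chemistry throughout.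
- Aldehyde 2 is converted into its 1,3‑dithiane F1 (propane‑1,3‑dithiol, BF3·OEt2).
- Lithiated F1 (n‑BuLi, THF, −78 °C) adds to 5 anti to the menthyloxy group to give lactone F2.
- The lithium enolate of F2 is hydroxylated with 2‑(phenylsulfonyl)‑3‑phenyloxaziridine to F3.
- The dianion of F3 (LDA, DMPU) is benzylated with 4 trans to the C4 substituent to give F4, which has the C3 configuration of 19.
- Ionic hydrogenation as in step 8 gives F5, and dithiane hydrolysis (MeI, CaCO3, aqueous MeCN) gives 16.

Step 8. Ionisation of an acyl acetal is sluggish, and elimination of the C4 proton from the oxocarbenium ion, or slow silane reduction of the C=N bond, may compete. The fallback sets out from 13 and rejoins at 14 by hydrolysis and reduction instead of ionic hydrogenation. Aqueous trifluoroacetic acid in THF hydrolyses the acetal to lactol F6 (anomeric mixture). NaBH4 in EtOH reduces its open aldehyde form to hydroxy acid F7, and acidification closes the lactone to 14.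

Step 10. Exchange of the hindered tertiary C3 hydroxyl onto boron may be slow, so that undirected hydride addition with poor or opposite facial selectivity competes; the benzylic alcohol formed may ionise in acetic acid. The fallback sets out from 16 and rejoins at 18 with catalyst control instead of substrate direction: Noyori transfer hydrogenation with RuCl[(R,R)‑TsDPEN](p‑cymene) and HCO2H/Et3N, which sets the R carbinol of an aryl ketone by the catalyst (no new compound, F0).

Step 9. Hydrogenation may go on to reduce the liberated aryl ketone without facial control, and the tertiary β‑hydroxy ketone may undergo retro‑aldol cleavage or lose the lactone carboxylate by β‑elimination if the medium turns basic. The fallback sets out from 14 and rejoins at 16 with a hydrogen‑free N–O cleavage: Mo(CO)6 in wet MeCN at 80 °C, where the N–O bond adds to zerovalent molybdenum and the imine is hydrolysed, so no reductant for the ketone is present (no new compound, F0).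

**Further compounds**

F1 | step 7 | 2‑[4‑(TBSO)‑3‑methoxyphenyl]‑1,3‑dithiane | COc1cc(C2SCCCS2)ccc1O[Si](C)(C)C(C)(C)C
F2 | step 7 | (4R,5R)‑4‑{2‑[4‑(TBSO)‑3‑methoxyphenyl]‑1,3‑dithian‑2‑yl}‑5‑(menthyloxy)dihydrofuran‑2(3H)‑one (C4 substituent trans to the C5 alkoxy group) | O=C1C[C@@H](C2(c3ccc(O[Si](C)(C)C(C)(C)C)c(OC)c3)SCCCS2)[C@H](O[C@@H]2C[C@H](C)CC[C@H]2C(C)C)O1
F3 | step 7 | (3R,4R,5R)‑3‑hydroxy derivative of F2 (hydroxyl trans to the C4 substituent) | O=C1[C@H](O)[C@@H](C2(c3ccc(O[Si](C)(C)C(C)(C)C)c(OC)c3)SCCCS2)[C@H](O[C@@H]2C[C@H](C)CC[C@H]2C(C)C)O1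
F4 | step 7 | (3S,4R,5R)‑3‑hydroxy‑3‑[4‑(TBSO)‑3‑methoxybenzyl] derivative of F2 (benzyl trans to the C4 substituent) | O=C1[C@](O)(Cc3ccc(O[Si](C)(C)C(C)(C)C)c(OC)c3)[C@@H](C2(c3ccc(O[Si](C)(C)C(C)(C)C)c(OC)c3)SCCCS2)[C@H](O[C@@H]2C[C@H](C)CC[C@H]2C(C)C)O1
F5 | step 7 | (3S,4S)‑3‑hydroxy‑3‑[4‑(TBSO)‑3‑methoxybenzyl]‑4‑{2‑[4‑(TBSO)‑3‑methoxyphenyl]‑1,3‑dithian‑2‑yl}dihydrofuran‑2(3H)‑one | O=C1[C@](O)(Cc3ccc(O[Si](C)(C)C(C)(C)C)c(OC)c3)[C@@H](C2(c3ccc(O[Si](C)(C)C(C)(C)C)c(OC)c3)SCCCS2)CO1
F6 | step 8 | 4‑hydroxy analogue of 13 (lactol, mixture of anomers at C4 of the fused system) | O=C1OC(O)[C@@H]2C(c4ccc(O[Si](C)(C)C(C)(C)C)c(OC)c4)=NO[C@]12Cc5ccc(O[Si](C)(C)C(C)(C)C)c(OC)c5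
F7 | step 8 | (4S,5S)‑5‑[4‑(TBSO)‑3‑methoxybenzyl]‑4‑(hydroxymethyl)‑3‑[4‑(TBSO)‑3‑methoxyphenyl]‑4,5‑dihydroisoxazole‑5‑carboxylic acid | OC[C@@H]1C(c2ccc(O[Si](C)(C)C(C)(C)C)c(OC)c2)=NO[C@]1(Cc1ccc(O[Si](C)(C)C(C)(C)C)c(OC)c1)C(=O)O
F0 | step 10 | none | none
F0 | step 9 | none | none
A1 | alternative 1 | (4R)‑4‑{(R)‑(TBSO)[4‑(TBSO)‑3‑methoxyphenyl]methyl}dihydrofuran‑2(3H)‑one | O=C1OC[C@@H](C1)[C@@H](O[Si](C)(C)C(C)(C)C)c1ccc(O[Si](C)(C)C(C)(C)C)c(OC)c1
A2 | alternative 1 | (3R,4S)‑3‑hydroxy derivative of A1 (hydroxyl trans to the C4 substituent) | O=C1OC[C@@H]([C@H]1O)[C@@H](O[Si](C)(C)C(C)(C)C)c1ccc(O[Si](C)(C)C(C)(C)C)c(OC)c1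
A3 | alternative 2 | (E)‑3‑[4‑(TBSO)‑3‑methoxyphenyl]allyl diazoacetate | COc1cc(/C=C/COC(=O)C=[N+]=[N-])ccc1O[Si](C)(C)C(C)(C)C
A4 | alternative 2 | (1S,5R,6R)‑6‑[4‑(TBSO)‑3‑methoxyphenyl]‑3‑oxabicyclo[3.1.0]hexan‑2‑one | O=C1OC[C@@H]2[C@@H](c3ccc(O[Si](C)(C)C(C)(C)C)c(OC)c3)[C@H]12
A5 | alternative 3 | (R,Z)‑4‑(TBSO)‑4‑[4‑(TBSO)‑3‑methoxyphenyl]but‑2‑enyl 2‑(methoxymethoxy)‑3‑[4‑(TBSO)‑3‑methoxyphenyl]propanoate (either configuration at C2 of the acid part) | COCOC(Cc1ccc(O[Si](C)(C)C(C)(C)C)c(OC)c1)C(=O)OC/C=C\[C@@H](O[Si](C)(C)C(C)(C)C)c1ccc(O[Si](C)(C)C(C)(C)C)c(OC)c1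
A6 | alternative 3 | 2‑(methoxymethoxy)‑2‑[4‑(TBSO)‑3‑methoxybenzyl]‑3‑{(R)‑(TBSO)[4‑(TBSO)‑3‑methoxyphenyl]methyl}pent‑4‑enoic acid with the C2 and C3 configurations that map onto C3 and C4 of 19 | COCO[C@](Cc1ccc(O[Si](C)(C)C(C)(C)C)c(OC)c1)(C(=O)O)[C@H](C=C)[C@@H](O[Si](C)(C)C(C)(C)C)c1ccc(O[Si](C)(C)C(C)(C)C)c(OC)c1
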